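**Retrosynthetic overview**

- The strategy rests on the ketone-bearing ring: acyl at C1, OH at C2, prenyl at C3, OH at C4, with C5–H and C6–H. C2–C5 is the carbon chain of a 2-prenylacetoacetate and C1/C6 is a two-carbon alkyne.
- Cutting ring bonds C1–C2 and C5–C6 gives a 2-prenyl-1-methoxy-1,3-bis(trimethylsilyloxy)butadiene and a terminal ynone whose acyl group is the complete (R)-2-silyloxy-3-arylpropanoyl side chain.
- The ynone goes back through a silylated Weinreb amide to (R)-danshensu, which supplies the catechol ring and the only stereocentre; the diene goes back to methyl acetoacetate and prenyl bromide.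
- Ring order: the catechol ring is bought; the resorcinol ring is built last by Diels–Alder reaction and aromatization, which also joins the two halves; only desilylation follows.

Key step: step 8

Remark: (R)-danshensu is used as the commercial free acid; enol-ether and ketene-acetal geometries and the transient sp3 centres of unisolated intermediates are left undefined because they are lost downstream. TBS = tert-butyldimethylsilyl, TMS = trimethylsilyl, MOM = methoxymethyl.

**Route**

Step 1
Reactants: 1 (R)-3-(3,4-dihydroxyphenyl)-2-hydroxypropanoic acid (danshensu)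
Product: 2 methyl (R)-3-(3,4-dihydroxyphenyl)-2-hydroxypropanoate
Conditions: MeOH, HCl (cat.), 50 °C, N2
Reagents that add atoms: methanol, CO
Why: Fischer esterification engages only the carboxyl group, and in acid the (R)-carbinol carbon is not enolised, so its configuration is carried over.

Step 2
Reactants: 2 methyl (R)-3-(3,4-dihydroxyphenyl)-2-hydroxypropanoate
Product: 3 methyl (R)-2-(tert-butyldimethylsilyloxy)-3-[3,4-bis(tert-butyldimethylsilyloxy)phenyl]propanoate
Conditions: TBSCl (3.6 equiv), imidazole (7.5 equiv), DMF, 0 °C → rt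
Reagents that add atoms: tert-butyldimethylsilyl chloride (TBSCl), CC(C)(C)[Si](C)(C)Cl
Why: Imidazole-promoted silylation (Corey conditions) should cap both phenols and the secondary alcohol without touching the ester or the stereocentre.

Step 3
Reactants: 3 methyl (R)-2-(tert-butyldimethylsilyloxy)-3-[3,4-bis(tert-butyldimethylsilyloxy)phenyl]propanoate
Product: 4 (R)-2-(tert-butyldimethylsilyloxy)-3-[3,4-bis(tert-butyldimethylsilyloxy)phenyl]-N-methoxy-N-methylpropanamide
Conditions: MeNH(OMe)·HCl (2 equiv), iPrMgCl (4 equiv), THF, −20 → 0 °C; aq. NH4Cl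
Reagents that add atoms: N,O-dimethylhydroxylamine hydrochloride, CNOC.Cl
Why: Aminolysis of the ester by the chloromagnesium amide formed in the flask (Weinreb amide synthesis) is a weakly basic acyl substitution that should leave the silyl ethers and the α-silyloxy stereocentre intact.

Step 4
Reactants: 4 (R)-2-(tert-butyldimethylsilyloxy)-3-[3,4-bis(tert-butyldimethylsilyloxy)phenyl]-N-methoxy-N-methylpropanamide; 5 ethynylmagnesium bromide (HC≡CMgBr)
Product: 7 (4R)-4-(tert-butyldimethylsilyloxy)-5-[3,4-bis(tert-butyldimethylsilyloxy)phenyl]pent-1-yn-3-one, via magnesium hemiaminal chelate 6 (not isolated)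
Conditions: HC≡CMgBr (3 equiv, 0.5 M in THF), THF, 0 °C → rt; cannulated into cold 1 M aq. HCl/Et2O, 0 °C
Reagents that add atoms: none
Why: In this Weinreb ketone synthesis the chelated tetrahedral adduct 6 blocks over-addition and α-deprotonation, and the cold acidic inverse quench protonates the released N,O-dimethylhydroxylamine before it can add to the ynone.

Step 5
Reactants: 8 methyl acetoacetate; 9 prenyl bromide (1-bromo-3-methylbut-2-ene)
Product: 11 methyl 2-(3-methylbut-2-en-1-yl)-3-oxobutanoate, via sodium enolate 10 (not isolated)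
Conditions: NaH (1.0 equiv), THF, 0 °C; then 9 (0.85 equiv), 0 °C → rt
Reagents that add atoms: none
Why: Acetoacetic ester alkylation, in which the soft stabilised enolate attacks the primary carbon of the allylic bromide (SN2), with the bromide as limiting reagent to hold back dialkylation.

Step 6
Reactants: 11 methyl 2-(3-methylbut-2-en-1-yl)-3-oxobutanoate
Product: 12 methyl 2-(3-methylbut-2-en-1-yl)-3-(trimethylsilyloxy)but-2-enoate
Conditions: TMSCl (1.5 equiv), Et3N (1.6 equiv), toluene, rt, 48 h; filtration under argon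
Reagents that add atoms: chlorotrimethylsilane (TMSCl), C[Si](C)(C)Cl
Why: Soft enolisation and O-silylation of the β-keto ester gives the conjugated silyl enol ether, the standard first stage of a Chan-type diene preparation.

Step 7
Reactants: 12 methyl 2-(3-methylbut-2-en-1-yl)-3-(trimethylsilyloxy)but-2-enoate
Product: 14 1-methoxy-2-(3-methylbut-2-en-1-yl)-1,3-bis(trimethylsilyloxy)buta-1,3-diene, via lithium dienolate 13 (not isolated)
Conditions: LiN(iPr)2 (commercial solution, 1.3 equiv), THF, −78 °C; then TMSCl (1.5 equiv), −78 → 20 °C; pentane, filtration under argon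
Reagents that add atoms: chlorotrimethylsilane (TMSCl), C[Si](C)(C)Cl
Why: Kinetic γ-deprotonation of the methyl group gives the ester-conjugated dienolate 13, which is far better stabilised than the anion from the prenyl CH2, and hard O-silylation then gives the 1,3-bis(silyloxy)diene, used without chromatography.

Step 8
Reactants: 7 (4R)-4-(tert-butyldimethylsilyloxy)-5-[3,4-bis(tert-butyldimethylsilyloxy)phenyl]pent-1-yn-3-one; 14 1-methoxy-2-(3-methylbut-2-en-1-yl)-1,3-bis(trimethylsilyloxy)buta-1,3-diene
Product: 16 (R)-2-(tert-butyldimethylsilyloxy)-3-[3,4-bis(tert-butyldimethylsilyloxy)phenyl]-1-[2,4-dihydroxy-3-(3-methylbut-2-en-1-yl)phenyl]propan-1-one, via cyclohexadiene cycloadduct 15 (not isolated)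
Conditions: 14 (2 equiv), toluene, 20 → 50 °C, argon; then THF, 0.5 M aq. HCl, 0 °C, brief
Reagents that add atoms: none
Why: The electron-rich dioxygenated diene 14 and the polarised ynone 7 should combine in a normal-demand, strongly asynchronous Diels–Alder reaction in which the diene CH2 terminus bonds to the unsubstituted alkyne carbon (ring bond C5–C6) and the ketene-acetal carbon bonds to the acyl-bearing alkyne carbon (ring bond C1–C2), giving cyclohexa-1,4-diene 15. Cold dilute acid then cleaves the two trimethylsilyl ethers, the C(OMe)(O) carbon collapses with loss of methanol and the dienone tautomerises, so the new carbocycle becomes the 2,4-dihydroxy-3-prenylphenyl ring and the sequence cannot revert. The closest known reaction type is the cycloaddition and aromatization of 1-alkoxy-1,3-bis(silyloxy)butadienes (Chan- and Brassard-type dienes) with acetylenic ketones and esters to 2,4-dihydroxyaryl carbonyl compounds. The one ring closed, the resorcinol ring, is formed by intermolecular (4+2) cycloaddition, which at its stepwise extreme is a vinylogous Mukaiyama–Michael addition followed by 6-exo-trig attack of the allenolate carbon on the silyloxycarbenium carbon. No stereocentre of the product is created: the ketal carbon of 15 is erased on aromatization, and the (R)-silyloxy carbon beside the ketone is a spectator because neither base nor Lewis acid is present. The step needs addition across the alkyne in one orientation instead of 1,2-attack on the carbonyl group, and this is secured by pairing the most nucleophilic diene terminus (CH2) with the unhindered ynone β-carbon, so that the ketone lies next to the oxygen derived from the ester and opposite the one derived from the acetoacetate ketone, with the prenyl group between the two hydroxyls.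

Step 9
Reactants: 16 (R)-2-(tert-butyldimethylsilyloxy)-3-[3,4-bis(tert-butyldimethylsilyloxy)phenyl]-1-[2,4-dihydroxy-3-(3-methylbut-2-en-1-yl)phenyl]propan-1-one
Product: 17 (R)-1-[2,4-dihydroxy-3-(3-methylbut-2-en-1-yl)phenyl]-3-(3,4-dihydroxyphenyl)-2-hydroxypropan-1-one (CNP0408242.1)
Conditions: Bu4NF (4.5 equiv), AcOH (5 equiv), THF, 0 °C → rt, argon
Reagents that add atoms: none
Why: Fluoride-mediated desilylation buffered with acetic acid should free the two catechol hydroxyls and the carbinol while keeping the medium too weakly basic to enolise the α-hydroxy ketone or oxidise the catechol, so the (R)-centre from danshensu is retained.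

**Compound list**

1 | (R)-3-(3,4-dihydroxyphenyl)-2-hydroxypropanoic acid (danshensu) | OC(=O)[C@H](O)Cc1ccc(O)c(O)c1 | starting material
2 | methyl (R)-3-(3,4-dihydroxyphenyl)-2-hydroxypropanoate | COC(=O)[C@H](O)Cc1ccc(O)c(O)c1 | intermediate
3 | methyl (R)-2-(tert-butyldimethylsilyloxy)-3-[3,4-bis(tert-butyldimethylsilyloxy)phenyl]propanoate | COC(=O)[C@H](O[Si](C)(C)C(C)(C)C)Cc1ccc(O[Si](C)(C)C(C)(C)C)c(O[Si](C)(C)C(C)(C)C)c1 | intermediate
4 | (R)-2-(tert-butyldimethylsilyloxy)-3-[3,4-bis(tert-butyldimethylsilyloxy)phenyl]-N-methoxy-N-methylpropanamide | CON(C)C(=O)[C@H](O[Si](C)(C)C(C)(C)C)Cc1ccc(O[Si](C)(C)C(C)(C)C)c(O[Si](C)(C)C(C)(C)C)c1 | intermediate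
5 | ethynylmagnesium bromide | C#C[Mg]Br | starting material
6 | bromomagnesium (4R)-4-(tert-butyldimethylsilyloxy)-5-[3,4-bis(tert-butyldimethylsilyloxy)phenyl]-3-[methoxy(methyl)amino]pent-1-yn-3-olate (C3 undefined, not isolated) | C#CC(O[Mg]Br)(N(C)OC)[C@H](O[Si](C)(C)C(C)(C)C)Cc1ccc(O[Si](C)(C)C(C)(C)C)c(O[Si](C)(C)C(C)(C)C)c1 | intermediate
7 | (4R)-4-(tert-butyldimethylsilyloxy)-5-[3,4-bis(tert-butyldimethylsilyloxy)phenyl]pent-1-yn-3-one | C#CC(=O)[C@H](O[Si](C)(C)C(C)(C)C)Cc1ccc(O[Si](C)(C)C(C)(C)C)c(O[Si](C)(C)C(C)(C)C)c1 | intermediate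
8 | methyl acetoacetate | COC(=O)CC(C)=O | starting material
9 | prenyl bromide (1-bromo-3-methylbut-2-ene) | CC(C)=CCBr | starting material
10 | sodium enolate of methyl acetoacetate (not isolated) | COC(=O)C=C(C)[O-].[Na+] | intermediate
11 | methyl 2-(3-methylbut-2-en-1-yl)-3-oxobutanoate (racemic, labile centre) | COC(=O)C(CC=C(C)C)C(C)=O | intermediate
12 | methyl 2-(3-methylbut-2-en-1-yl)-3-(trimethylsilyloxy)but-2-enoate | COC(=O)C(CC=C(C)C)=C(C)O[Si](C)(C)C | intermediate
13 | lithium 1-methoxy-2-(3-methylbut-2-en-1-yl)-3-(trimethylsilyloxy)buta-1,3-dien-1-olate (not isolated) | COC([O-])=C(CC=C(C)C)C(=C)O[Si](C)(C)C.[Li+] | intermediate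
14 | 1-methoxy-2-(3-methylbut-2-en-1-yl)-1,3-bis(trimethylsilyloxy)buta-1,3-diene | COC(O[Si](C)(C)C)=C(CC=C(C)C)C(=C)O[Si](C)(C)C | intermediate
15 | (2R)-2-(tert-butyldimethylsilyloxy)-3-[3,4-bis(tert-butyldimethylsilyloxy)phenyl]-1-[6-methoxy-5-(3-methylbut-2-en-1-yl)-4,6-bis(trimethylsilyloxy)cyclohexa-1,4-dien-1-yl]propan-1-one (ring C6 undefined, not isolated) | COC1(O[Si](C)(C)C)C(CC=C(C)C)=C(O[Si](C)(C)C)CC=C1C(=O)[C@H](O[Si](C)(C)C(C)(C)C)Cc2ccc(O[Si](C)(C)C(C)(C)C)c(O[Si](C)(C)C(C)(C)C)c2 | intermediate
16 | (R)-2-(tert-butyldimethylsilyloxy)-3-[3,4-bis(tert-butyldimethylsilyloxy)phenyl]-1-[2,4-dihydroxy-3-(3-methylbut-2-en-1-yl)phenyl]propan-1-one | CC(C)=CCc1c(O)ccc(C(=O)[C@H](O[Si](C)(C)C(C)(C)C)Cc2ccc(O[Si](C)(C)C(C)(C)C)c(O[Si](C)(C)C(C)(C)C)c2)c1O | intermediate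
17 | (R)-1-[2,4-dihydroxy-3-(3-methylbut-2-en-1-yl)phenyl]-3-(3,4-dihydroxyphenyl)-2-hydroxypropan-1-one (CNP0408242.1) | CC(C)=CCc1c(O)ccc(C(=O)[C@H](O)Cc2ccc(O)c(O)c2)c1O | target

**Count**

Total steps: 9. Longest linear sequence: 6 steps (steps 1, 2, 3, 4, 8, 9 from danshensu); the diene branch (steps 5–7) joins at step 8.

**Steps most likely to fail, with fallbacks**

1. Step 8. The cycloaddition may stop at the open-chain conjugate-addition stage, may be diverted to attack at the carbonyl carbon, or the moisture-sensitive diene may hydrolyse before it reacts; aromatization could also proceed with loss of silanol and retention of the O-methyl group. The fallback sets out from Weinreb amide 4 and returns at target 17, replacing ring construction by acylation of a preformed aryl nucleophile. Commercial 1,3-bis(methoxymethoxy)benzene is lithiated between the two acetal oxygens (n-BuLi, THF, 0 °C) to 2-lithio-1,3-bis(methoxymethoxy)benzene F1. This is alkylated with prenyl bromide 9 (optionally with catalytic CuI) to 1,3-bis(methoxymethoxy)-2-(3-methylbut-2-en-1-yl)benzene F2. A second directed ortho-lithiation (n-BuLi, TMEDA, THF, −20 °C) gives [2,4-bis(methoxymethoxy)-3-(3-methylbut-2-en-1-yl)phenyl]lithium F3. Addition of F3 to 4 at −78 °C gives (R)-1-[2,4-bis(methoxymethoxy)-3-(3-methylbut-2-en-1-yl)phenyl]-2-(tert-butyldimethylsilyloxy)-3-[3,4-bis(tert-butyldimethylsilyloxy)phenyl]propan-1-one F4. Buffered fluoride as in step 9 gives (R)-1-[2,4-bis(methoxymethoxy)-3-(3-methylbut-2-en-1-yl)phenyl]-3-(3,4-dihydroxyphenyl)-2-hydroxypropan-1-one F5. Methanolic HCl at room temperature then removes the two MOM acetals to give 17; acid-induced cyclisation of the prenyl group onto a neighbouring phenol is the process to watch there.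

2. Step 4. The released N,O-dimethylhydroxylamine may add to the ynone during work-up, or addition to the hindered α-silyloxy amide may be slow enough for acetylide-mediated epimerisation to compete. The fallback sets out from Weinreb amide 4 and returns at ynone 7. Reduction with iBu2AlH (THF, −78 °C) gives (R)-2-(tert-butyldimethylsilyloxy)-3-[3,4-bis(tert-butyldimethylsilyloxy)phenyl]propanal F6, used crude. Addition of ethynylmagnesium bromide 5 at −78 °C gives (4R)-4-(tert-butyldimethylsilyloxy)-5-[3,4-bis(tert-butyldimethylsilyloxy)phenyl]pent-1-yn-3-ol F7 as a mixture of C3 epimers. Oxidation with Dess–Martin periodinane (CH2Cl2, NaHCO3) gives 7; no amine is present at the ynone stage.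

3. Step 9. Cleavage of the hindered secondary silyl ether next to the ketone may lag behind that of the aryl ethers, and longer exposure or weaker buffering invites epimerisation or enediol isomerisation of the α-hydroxy ketone. The fallback sets out from 16 and returns at target 17, using two orthogonal stages. KHF2 in MeOH at room temperature, which is selective for phenolic silyl ethers, gives (R)-2-(tert-butyldimethylsilyloxy)-1-[2,4-dihydroxy-3-(3-methylbut-2-en-1-yl)phenyl]-3-(3,4-dihydroxyphenyl)propan-1-one F8. The remaining alkyl silyl ether is then removed under acidic, non-enolising conditions (48% aq. HF, MeCN, 0 °C) to give 17.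

**Further compounds**

F1 | step 8 | 2-lithio-1,3-bis(methoxymethoxy)benzene | COCOc1cccc(OCOC)c1[Li]
F2 | step 8 | 1,3-bis(methoxymethoxy)-2-(3-methylbut-2-en-1-yl)benzene | COCOc1cccc(OCOC)c1CC=C(C)C
F3 | step 8 | [2,4-bis(methoxymethoxy)-3-(3-methylbut-2-en-1-yl)phenyl]lithium | [Li]c1ccc(OCOC)c(CC=C(C)C)c1OCOC
F4 | step 8 | (R)-1-[2,4-bis(methoxymethoxy)-3-(3-methylbut-2-en-1-yl)phenyl]-2-(tert-butyldimethylsilyloxy)-3-[3,4-bis(tert-butyldimethylsilyloxy)phenyl]propan-1-one | COCOc1ccc(C(=O)[C@H](O[Si](C)(C)C(C)(C)C)Cc2ccc(O[Si](C)(C)C(C)(C)C)c(O[Si](C)(C)C(C)(C)C)c2)c(OCOC)c1CC=C(C)C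
F5 | step 8 | (R)-1-[2,4-bis(methoxymethoxy)-3-(3-methylbut-2-en-1-yl)phenyl]-3-(3,4-dihydroxyphenyl)-2-hydroxypropan-1-one | COCOc1ccc(C(=O)[C@H](O)Cc2ccc(O)c(O)c2)c(OCOC)c1CC=C(C)C
F6 | step 4 | (R)-2-(tert-butyldimethylsilyloxy)-3-[3,4-bis(tert-butyldimethylsilyloxy)phenyl]propanal | O=C[C@H](O[Si](C)(C)C(C)(C)C)Cc1ccc(O[Si](C)(C)C(C)(C)C)c(O[Si](C)(C)C(C)(C)C)c1
F7 | step 4 | (4R)-4-(tert-butyldimethylsilyloxy)-5-[3,4-bis(tert-butyldimethylsilyloxy)phenyl]pent-1-yn-3-ol (both C3 epimers) | C#CC(O)[C@H](O[Si](C)(C)C(C)(C)C)Cc1ccc(O[Si](C)(C)C(C)(C)C)c(O[Si](C)(C)C(C)(C)C)c1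
F8 | step 9 | (R)-2-(tert-butyldimethylsilyloxy)-1-[2,4-dihydroxy-3-(3-methylbut-2-en-1-yl)phenyl]-3-(3,4-dihydroxyphenyl)propan-1-one | CC(C)=CCc1c(O)ccc(C(=O)[C@H](O[Si](C)(C)C(C)(C)C)Cc2ccc(O)c(O)c2)c1O
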